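Target comes from a step that needs starting material, dissolved reagent and free catalyst together, so we ask what each flask gives that step and what share of the lost starting material it receives.

- Wednesday's: starting material 5.0 mM; second substrate 0.500 equiv; gas 0.43 mM (held); free catalyst 2.2 mol%; temperature 20 °C; time 2.0 s
- Monday's: starting material 5.0 mM; second substrate 0.500 equiv; gas 0.43 mM (held); free catalyst 2.2 mol%; temperature 40 °C; time 2.0 s

    2 free catalyst → spent catalyst (k1 = 2490 M⁻¹ s⁻¹, Ea1 = 41.0 kJ mol⁻¹)
    2 starting material → homo dimer (k2 = 35.6 M⁻¹ s⁻¹, Ea2 = 35.0 kJ mol⁻¹)
    second substrate + reagent + free catalyst → free catalyst + second product (k3 = 3.77 × 10⁵ M⁻² s⁻¹, Ea3 = 19.0 kJ mol⁻¹)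
    gas ⇌ reagent, rate k4*(csat - [reagent]) (k4 = 10.1 s⁻¹, csat = 0.43 mM)
    starting material + reagent + free catalyst → free catalyst + target (k5 = 3.42 × 10⁶ M⁻² s⁻¹, Ea5 = 13.0 kJ mol⁻¹)
    (constants at 40 °C)

- which flask leads in amount of target, in percent of the starting material charged ("all alike" within 1.5 percentage points) (Wednesday's / Monday's / all alike)
- how much target is there at the end, in percent of the starting material charged: Wednesday's
- how much target is there at the end, in percent of the starting material charged: Monday's

- percent here means starting material units held: one homo dimer counts as two
- where a step has two of a species, its rate is k times that concentration squared, and two are used at each turn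
- at the start none of reagent is dissolved
- at 40 °C the constants are as listed, elsewhere as the activation energies make them

First, does the gas keep up? The free catalyst charge is 0.110 mM, so at the start of Monday's flask the target step draws reagent at 1.88 s⁻¹, less than the transfer coefficient of 10.1 s⁻¹. The second substrate draws 0.104 s⁻¹, much less, and we drop it. Transfer settles in about 0.0990 s, much shorter than the run, so we treat it as settled: saturation times transfer over transfer plus draw gives 0.362 mM of reagent on Monday's. Wednesday's target step is slower by a factor of 1.4, which gives 0.380 mM.

Second, where does the starting material go? On Monday's the target path removes 0.136 s⁻¹ and the homo dimer path 0.356 s⁻¹. This gives 27.7 % as Monday's target share, the target path's rate over both paths together, a selectivity. Wednesday's paths, 0.102 s⁻¹ and 0.142 s⁻¹, give a higher share of 41.7 %.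

Third, does the share last, and how much is consumed? At steady reagent, the target path over the homo dimer path goes as free catalyst over starting material, and both fall. Second-order loss leaves 47.7 % of the free catalyst on Monday's and 72.8 % on Wednesday's. As a working assumption we hold the share through the run and let starting material fall in the same second-order way, which consumes 49.6 % on Monday's and 32.8 % on Wednesday's. Share times consumption gives 13.7 % on Monday's and 13.7 % on Wednesday's, so we say all alike.

The forecast also says all alike, with 13.8 % for Wednesday's and 13.2 % for Monday's, which is lower than our Monday's figure; its grounds are that “Warming speeds target formation but speeds catalyst death and homodimerisation more”.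

The simulation gives all alike, with 13.8 % on Wednesday's and 13.2 % on Monday's. On Monday's flask, starting material goes to homo dimer 2.6 times as fast as to target at 0.400 s and 2.4 times as fast at 2.00 s, target shares of 27.8 % and 29.0 % of the loss at those two moments. With 3.7 mol% of free catalyst and all else as on Monday's, the share reckoned for the start rises from 27.7 % to 36.8 %, and that neighbour ends with 17.5 % of target from 52.0 % of starting material consumed.

The constants used here were drawn at random within sensible limits; the result is computed.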